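Expect slowness first: at 5.00 h the maple readings add up to 2.20 % of product, against a scatter of 1 percentage point on each reading, so do not judge handedness from samples that early.

- maple: left-handed substrate 0.021 M; right-handed substrate 0.021 M; partner 0.13 M; precatalyst 42 µM; run made earlier
- flask: left-handed substrate 0.021 M; partner 0.0840 M; precatalyst 42 µM; right-handed substrate 0.021 M; time 2.0 d

- maple (time / h: left-handed product / %, right-handed product / %, left-handed substrate / %): 0.667: 0.6, 0, 49.5; 2.00: 0, 1.1, 49.1; 3.00: 0.5, 0.6, 50.4; 5.00: 1.9, 0.3, 45.7; 8.00: 8.2, 2.5, 44.4; 10.0: 10.3, 3.7, 43.7

(standard deviation of a reading: 1 percentage point)

- free catalyst is single-handed; left-handed substrate and right-handed substrate are mirror images of each other, charged as a racemate, each of them at the stated concentration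
- reactions considered so far: 2 free catalyst -> spent catalyst; left-handed substrate <-> right-handed substrate; partner + free catalyst + left-handed substrate -> free catalyst + left-handed product; partner + precatalyst -> free catalyst + spent reagent; partner + free catalyst + right-handed substrate -> free catalyst + right-handed product
- an excess is the difference of the two amounts in percent of their sum
- an excess is below zero if the other one leads

- excess of left-handed product over right-handed product in the product at 5.0 h
- excess of left-handed product over right-handed product in the product at 2.0 d
- part of the left-handed substrate and right-handed substrate charged together that has reacted at 2.0 d

Begin with the main step. Free catalyst and partner turn each substrate into its product, at a rate proportional to partner, free catalyst and that substrate. Divide the two rates: partner and free catalyst cancel, leaving the ratio of the substrate concentrations times a constant s, the selectivity factor. On this step by itself, the left-handed substrate in the maple run stands at 39.7 % at 10.0 h.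

Now add the interconversion of the substrates. The maple reading is 43.7 %, higher by 4 points and close to the racemic 43.0 %. So take the substrate ratio as one, and the product ratio then reads s directly. The last two maple rows give s = 2.98. Define e = (s − 1)/(s + 1), the excess of left-handed product while the substrate stays racemic: 49.8 %, a reading that carries its scatter.

Add the rest: partner activates precatalyst, and free catalyst pairs off into spent catalyst. These steps change free catalyst and partner, the two terms that cancelled, so they alter the speed and leave e standing as long as the substrate stays racemic. My reckoning for the flask is therefore 49.8 % at both times asked, and it gives no conversion.

The forecast expects the excess “roughly constant instead of collapsing with conversion”. It gives 50 % (38 % to 62 %) early, 47 % (30 % to 58 %) at the end, and 50 % reacted (25 % to 75 %).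

The flask gives 46.7 % and 46.0 %, with 35.9 % reacted, 14 points below the forecast. At 2.00 d spent catalyst holds 70.4 % of the catalyst charged in the flask, yet with the step that forms it struck out the final excess is 45.2 %. Of the 35.9 % reacted, e assigns 26.9 % to left-handed product; the flask holds 26.2 %.

    2 free catalyst → spent catalyst (k = 0.410 /M/s)
    left-handed substrate ⇌ right-handed substrate (k = 5.40 × 10⁻⁵ /s)
    partner + free catalyst + left-handed substrate → free catalyst + left-handed product (k = 3.60 /M²/s)
    partner + precatalyst → free catalyst + spent reagent (k = 2.30 × 10⁻⁴ /M/s)
    partner + free catalyst + right-handed substrate → free catalyst + right-handed product (k = 1.30 /M²/s)

Take a neighbour flask charged with 1.0 × 10⁻⁴ M of precatalyst. There e is still 49.8 %, and on its 49.7 % reacted it assigns 37.2 % to left-handed product and 12.5 % to right-handed product. The computed neighbour gives an excess of 45.5 % at 2.00 d, with 36.1 % of left-handed product and 13.5 % of right-handed product.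

The runs are calculated for an exercise; the scatter is artificial.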